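Count the reagent. It is the limiting reagent, 35.0 mM against 210 mM of starting material and second substrate together, and what of it reacts goes to one or the other.

| flask | starting material | reagent | second substrate | protic impurity | temperature | remark | time |
|---|---|---|---|---|---|---|---|
| grey | 35 mM | 35 mM | 175 mM | 0.70 mM | 15 °C | run made earlier |  |
| teal | 49 mM | 35 mM | 175 mM | 0.70 mM | 26 °C | run made earlier |  |
| blue | 77 mM | 35 mM | 175 mM | 0.70 mM | 15 °C | run made earlier |  |
| south-west | 35 mM | 35.0 mM (fed, over 1.5 min) | 175 mM | 0.700 mM | 20 °C | all else is in the flask from the start; the feed brings no volume worth counting | 2.0 min |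
| east | 35 mM | 35.0 mM | 175 mM (fed, over 1.5 min) | 0.700 mM | 20 °C | all else is in the flask from the start; the feed brings no volume worth counting | 2.0 min |
| north | 35 mM | 35.0 mM | 175 mM | 0.700 mM | 20 °C | everything together at the start | 2.0 min |
| north-west | 35 mM | 35.0 mM (fed, over 1.5 min) | 175 mM | 0.700 mM |  | the addition at −10 °C, then warmed to 20 °C; the feed brings no volume worth counting | 2.0 min |

| run | time / s | target / % | starting material / % |
|---|---|---|---|
| grey | 10.0 | 9.1 | 84.4 |
| grey | 20.0 | 9.2 | 75.5 |
| grey | 30.0 | 8.6 | 72.0 |
| grey | 50.0 | 7.5 | 66.0 |
| grey | 80.0 | 6.5 | 62.4 |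
| teal | 20.0 | 10.6 | 73.3 |
| teal | 40.0 | 11.2 | 67.4 |
| teal | 60.0 | 9.9 | 61.2 |
| teal | 80.0 | 11.0 | 57.7 |
| teal | 90.0 | 11.1 | 56.7 |
| blue | 10.0 | 8.4 | 85.6 |
| blue | 25.0 | 7.2 | 78.0 |
| blue | 40.0 | 5.6 | 73.5 |
| blue | 60.0 | 4.5 | 70.6 |
| blue | 90.0 | 5.9 | 65.4 |

(readings scatter by 0.5 percentage points)

1. the flask that comes out highest in amount of target, in percent of the starting material charged, or "all alike" when all lie within 1.5 percentage points (south-west / east / north / north-west / all alike)
2. target at the end, in percent of the starting material charged, south-west
3. target at the end, in percent of the starting material charged, east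
4. target at the end, in percent of the starting material charged, north
5. target at the end, in percent of the starting material charged, north-west

- candidate steps: starting material + reagent -> target; second substrate + protic impurity -> quenched substrate; target -> over-reaction product; second substrate + reagent -> second product; target <-> isomer of the product; starting material + second substrate -> cross product

Two chemists disagree. Ada balances the reagent. She takes the late fall of starting material in grey, 0.00187 s⁻¹, as a slow loss that uses no reagent. Removing it leaves 72.5% of the starting material at 80.0 s, so she reads 27.5% for s, the reagent share: the part of the charged reagent that ends on starting material. The odds s/(1−s) are then 0.380.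

She carries that s from 15 °C to 20 °C unchanged; feeding the reagent leaves both partners near their charges, she says, so south-west stays near it. Feeding second substrate over 1.5 min holds its mean level during the feed near 87.5 mM, she reckons, which raises the odds by a factor of 2 and puts s at 43.2% in east. Her pick is east.

Ben watches the clock. In grey, target drops from 9.1% at 10.0 s to 6.5% at 80.0 s while starting material keeps falling, so he wants target formed late. His forecast for north-west reads: “reagent accumulates cold, then reacts late on warming, so the isomer has not caught up”. It gives 10.5% for south-west, 13.5% for east, 8.2% for north and 14% for north-west, and picks north-west.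

The simulation gives 7.93% for south-west, 18.4% for east, 8.63% for north and 10.4% for north-west, so east comes out highest.

    starting material + reagent → target (k = 0.800 M⁻¹ s⁻¹, Ea = 36.0 kJ mol⁻¹)
    second substrate + protic impurity → quenched substrate (k = 250 M⁻¹ s⁻¹, Ea = 41.0 kJ mol⁻¹)
    target → over-reaction product (k = 1.20 × 10⁻⁵ s⁻¹, Ea = 108 kJ mol⁻¹)
    second substrate + reagent → second product (k = 0.440 M⁻¹ s⁻¹, Ea = 54.0 kJ mol⁻¹)
    target ⇌ isomer of the product (K = 1.90, k = 0.150 s⁻¹, Ea = 82.0 kJ mol⁻¹, ΔH = −82.0 kJ mol⁻¹)
    starting material + second substrate → cross product (k = 0.0180 M⁻¹ s⁻¹, Ea = 47.0 kJ mol⁻¹)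
    (constants at 20 °C)

In east, of the 35.0 mM of reagent charged, target, isomer of the product and over-reaction product together hold 18.7 mM, second product holds 16.3 mM, and 0.110% of the charge stands unreacted, so s is 53.4%, above Ada's 43.2%. The neighbour of east with 14 mM of reagent has s at 60.1% and target at 8.29%. Ben's lag has its place on the scale of target's forward half-life into the isomer, 0.077 min in east at 0.223 min, which is short against 2.0 min. East's target still stands at 18.3% at 20.0 min, but by then starting material has gone from 37.4% to 2.19% and cross product has reached 44.4%.

The runs are calculated with made-up constants, noise included.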